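**Retrosynthetic overview**
- Last bond made: C3–CH2OH, by a trans-selective aldol of the hydroxy-lactone dianion with formaldehyde (C3 set from C4).
- Key bond: C5–C1' (quaternary, oxygen-bearing ring carbon to the side chain). Hydrogen-atom transfer to a γ-methylidene lactone gives a tertiary C5 radical, which nickel couples with the C17 alkyl iodide anti to the C4 silyloxy group (C5 set from C4).
- γ-Methylidene lactone: gold-catalysed 5-exo-dig lactonisation of (S)-3-hydroxypent-4-ynoic acid, obtained from a β-lactone made by asymmetric ketene–ynal [2+2] (sets C4).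
- Side-chain iodide: C5 alkenyl + C6 + C6, by alkyl–alkenyl Suzuki coupling (fixes the E-alkene) and copper-catalysed Grignard coupling.
- Ring order: β-lactone (temporary, step 3), then the γ-lactone (step 5, the only ring of the target); no ring is formed after the key step.

Assumption: the enantiomer of the aluminium catalyst in step 3 is chosen so that the β-lactone is (S); the (R,R)-ligand is expected to do this, otherwise its antipode is used.

**Route**

Step 1
Reactants: 1 1-bromo-6-chlorohexane; 2 (E)-pent-1-en-1-ylboronic acid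
Product: 3 (E)-11-chloroundec-4-ene
Conditions: Pd(OAc)2 (5 mol %), P(t-Bu)2Me (10 mol %), KOt-Bu (3 equiv), tert-amyl alcohol, 23 °C
Reagents that add atoms: none
Why: Alkyl–alkenyl Suzuki–Miyaura coupling under conditions developed for primary alkyl bromides with β-hydrogens; zerovalent palladium inserts into C–Br and not C–Cl, and the alkenylboron partner transfers with retention of the E geometry, which fixes the only double bond of the target.

Step 2
Reactants: 3 (E)-11-chloroundec-4-ene; 4 1,6-diiodohexane
Product: 6 (E)-17-iodoheptadec-4-ene, via (E)-undec-7-en-1-ylmagnesium chloride 5 (not isolated)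
Conditions: Mg (iodine-activated), THF, 65 °C; then added slowly to 4 (4 equiv), Li2CuCl4 (3 mol %), THF, –30 → 0 °C
Reagents that add atoms: none
Why: Copper-catalysed Grignard–alkyl halide (Kochi-type) sp3–sp3 coupling; the fourfold excess of diiodide and inverse addition hold the reaction at mono-substitution, and the remote E-alkene is not touched.

Step 3
Reactants: 7 3-(trimethylsilyl)prop-2-ynal; 8 acetyl bromide
Product: 10 (S)-4-[(trimethylsilyl)ethynyl]oxetan-2-one, via ketene 9 (not isolated)
Conditions: (R,R)-MeAl[(TfNCH(i-Pr)CH2)2NBn] (10 mol %), i-Pr2NEt (1.7 equiv), CH2Cl2, –50 °C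
Reagents that add atoms: none
Why: Catalytic asymmetric acyl halide–aldehyde cyclocondensation (ketene–aldehyde [2+2], Wynberg-type β-lactone synthesis); the chiral aluminium Lewis acid binds the ynal and directs ketene to one face, setting the future C4 carbinol as S, and alkynyl aldehydes are good substrates for it.

Step 4
Reactants: 10 (S)-4-[(trimethylsilyl)ethynyl]oxetan-2-one
Product: 11 (S)-3-hydroxypent-4-ynoic acid
Conditions: KOH (3 equiv), MeOH/H2O, 0 → 20 °C; then 1 M HCl to pH 2
Reagents that add atoms: potassium hydroxide, [K+].[OH-]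
Why: Saponification of the β-lactone by acyl–oxygen cleavage (retention at the carbinol carbon) with concomitant hydroxide-induced protodesilylation of the alkynylsilane.

Step 5
Reactants: 11 (S)-3-hydroxypent-4-ynoic acid
Product: 13 (S)-4-[(tert-butyldimethylsilyl)oxy]-5-methylideneoxolan-2-one, via (S)-4-hydroxy-5-methylideneoxolan-2-one 12 (not isolated)
Conditions: AuCl (5 mol %), MeCN, 20 °C; then imidazole (3 equiv), TBSCl (1.5 equiv), DMF, 0 → 20 °C
Reagents that add atoms: tert-butyldimethylsilyl chloride, CC(C)(C)[Si](C)(C)Cl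
Why: Gold-catalysed 5-exo-dig cycloisomerisation of a 4-alkynoic acid (anti-oxyauration, then protodeauration) gives the γ-methylidene lactone under neutral conditions, and silylation in the same flask prevents dehydration to the dienyl butenolide; the stereocentre is not involved.

Step 6
Reactants: 13 (S)-4-[(tert-butyldimethylsilyl)oxy]-5-methylideneoxolan-2-one; 6 (E)-17-iodoheptadec-4-ene (1.5 equiv)
Product: 14 (4S,5R)-4-[(tert-butyldimethylsilyl)oxy]-5-[(E)-heptadec-13-en-1-yl]-5-methyloxolan-2-one
Conditions: Mn(dpm)3 (dpm = 2,2,6,6-tetramethylheptane-3,5-dionate, 20 mol %), Ni(acac)2 (5 mol %), Ph(i-PrO)SiH2 (2 equiv), K2CO3 (1.5 equiv), 1,2-dichloroethane/propylene carbonate, 23 °C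
Reagents that add atoms: none
Why: Proposed new method: a manganese hydride formed from Mn(dpm)3 and the silane transfers a hydrogen atom to the electron-rich exocyclic CH2 of the enol ester (Markovnikov), the planar tertiary α-acyloxy C5 radical is captured by the alkylnickel species formed from 6 on the ring face opposite the bulky C4 silyloxy group, and C–C reductive elimination from trivalent nickel forms the quaternary centre with the chain trans to the oxygen substituent (5R); the closest known reaction type is the manganese hydride/nickel dual-catalysed branch-selective hydroalkylation of 1,1-disubstituted olefins with primary alkyl iodides to give quaternary carbons, together with iron hydride-mediated reductive couplings of oxygen-substituted donor olefins.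

Step 7
Reactants: 14 (4S,5R)-4-[(tert-butyldimethylsilyl)oxy]-5-[(E)-heptadec-13-en-1-yl]-5-methyloxolan-2-one
Product: 15 (4S,5R)-5-[(E)-heptadec-13-en-1-yl]-4-hydroxy-5-methyloxolan-2-one
Conditions: HF·pyridine, THF, 0 → 20 °C
Reagents that add atoms: none
Why: Fluoride-mediated silyl ether cleavage under acidic, non-basic conditions, which avoids β-elimination of the β-oxygenated lactone; no stereocentre is touched, and the minor C5 epimer is removed by chromatography at the stage of 14 beforehand.

Step 8
Reactants: 15 (4S,5R)-5-[(E)-heptadec-13-en-1-yl]-4-hydroxy-5-methyloxolan-2-one; 16 formaldehyde (monomer, from cracked paraformaldehyde)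
Product: 18 (3S,4S,5R)-5-[(E)-heptadec-13-en-1-yl]-4-hydroxy-3-(hydroxymethyl)-5-methyloxolan-2-one, via dilithium alkoxide-enolate dianion 17 (not isolated)
Conditions: LiN(i-Pr)2 (2.4 equiv), THF, –78 → –40 °C; CH2O (gas), –78 °C; aq NH4Cl
Reagents that add atoms: none
Why: Fráter–Seebach-type dianion chemistry run as an aldol: the dilithium alkoxide–enolate of the β-hydroxy-γ-lactone reacts with formaldehyde at C3 on the face opposite the C4 alkoxide, giving the 3,4-trans product (3S) without epimerising C4 or C5.

**Compound list**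
1 | 1-bromo-6-chlorohexane | ClCCCCCCBr | starting material
2 | (E)-pent-1-en-1-ylboronic acid | CCC/C=C/B(O)O | starting material
3 | (E)-11-chloroundec-4-ene | CCC/C=C/CCCCCCCl | intermediate
4 | 1,6-diiodohexane | ICCCCCCI | starting material
5 | (E)-undec-7-en-1-ylmagnesium chloride | CCC/C=C/CCCCCC[Mg]Cl | intermediate
6 | (E)-17-iodoheptadec-4-ene | CCC/C=C/CCCCCCCCCCCCI | intermediate
7 | 3-(trimethylsilyl)prop-2-ynal | C[Si](C)(C)C#CC=O | starting material
8 | acetyl bromide | CC(=O)Br | starting material
9 | ketene (ethenone) | C=C=O | intermediate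
10 | (S)-4-[(trimethylsilyl)ethynyl]oxetan-2-one | O=C1C[C@H](O1)C#C[Si](C)(C)C | intermediate
11 | (S)-3-hydroxypent-4-ynoic acid | OC(=O)C[C@H](O)C#C | intermediate
12 | (S)-4-hydroxy-5-methylideneoxolan-2-one | C=C1OC(=O)C[C@@H]1O | intermediate
13 | (S)-4-[(tert-butyldimethylsilyl)oxy]-5-methylideneoxolan-2-one | C=C1OC(=O)C[C@@H]1O[Si](C)(C)C(C)(C)C | intermediate
14 | (4S,5R)-4-[(tert-butyldimethylsilyl)oxy]-5-[(E)-heptadec-13-en-1-yl]-5-methyloxolan-2-one | CCC/C=C/CCCCCCCCCCCC[C@@]1(C)OC(=O)C[C@@H]1O[Si](C)(C)C(C)(C)C | intermediate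
15 | (4S,5R)-5-[(E)-heptadec-13-en-1-yl]-4-hydroxy-5-methyloxolan-2-one | CCC/C=C/CCCCCCCCCCCC[C@@]1(C)OC(=O)C[C@@H]1O | intermediate
16 | formaldehyde | C=O | starting material
17 | dilithium alkoxide-enolate of 15 (lithium 4-oxido-2-lithiooxy-4,5-dihydrofuran form) | CCC/C=C/CCCCCCCCCCCC[C@@]1(C)OC(O[Li])=C[C@@H]1O[Li] | intermediate
18 | (3S,4S,5R)-5-[(E)-heptadec-13-en-1-yl]-4-hydroxy-3-(hydroxymethyl)-5-methyloxolan-2-one | CCC/C=C/CCCCCCCCCCCC[C@@]1(C)OC(=O)[C@@H](CO)[C@@H]1O | target

**Step count and risks**

Total step count: 8 (2 for the side-chain iodide, 3 for the enol lactone, 3 from the coupling to the target).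
Longest linear sequence: 6 steps (steps 3 to 8).

Steps most likely to fail:

Step 6. The enol lactone is an untested donor for the manganese hydride/nickel hydroalkylation. The risks are simple reduction of 13 to the 5-methyl lactone, carbonate-induced loss of silanol from 13, hydrogen-atom transfer to the remote E-alkene of 6 with isomerisation, and incomplete facial control. The fallback sets out from 13 (and, for the chain, from Grignard reagent 5) and comes back at 14. The same C5 radical is generated from 13 with Fe(acac)3 (0.5 equiv) and Ph(i-PrO)SiH2 in THF/i-PrOH at 23 °C and trapped by benzyl acrylate (acrylic acid carrying a benzyl protecting group) in a Giese addition, again anti to the silyloxy group, to give benzyl 3-[(2R,3S)-3-[(tert-butyldimethylsilyl)oxy]-2-methyl-5-oxooxolan-2-yl]propanoate F1. Hydrogenolysis (H2, Pd/C, EtOAc) gives 3-[(2R,3S)-3-[(tert-butyldimethylsilyl)oxy]-2-methyl-5-oxooxolan-2-yl]propanoic acid F2. This is esterified with N-hydroxyphthalimide (N,N'-diisopropylcarbodiimide, DMAP cat., CH2Cl2) to 1,3-dioxoisoindolin-2-yl 3-[(2R,3S)-3-[(tert-butyldimethylsilyl)oxy]-2-methyl-5-oxooxolan-2-yl]propanoate F3. In parallel 5 is coupled with 1-bromo-4-chlorobutane (Li2CuCl4 cat., THF, –30 °C, selective at bromide) to (E)-15-chloropentadec-4-ene F4. F4 is converted with Mg into (E)-pentadec-11-en-1-ylmagnesium chloride F5 and with ZnCl2 (0.5 equiv) into bis[(E)-pentadec-11-en-1-yl]zinc F6. Nickel-catalysed decarboxylative alkyl–alkyl coupling of F3 with F6 (NiCl2(dme) 20 mol %, 4,4'-di-tert-butyl-2,2'-bipyridine 40 mol %, THF/DMF, 25 °C) then gives 14. In this variant the E-alkene is never exposed to a metal hydride.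

Step 8. The formaldehyde aldol of the dianion can give low conversion, double hydroxymethylation or poly(oxymethylene) adducts. The fallback sets out from 15 (through dianion 17) and comes back at 18. Dianion 17 is alkylated instead with 4-methoxybenzyl chloromethyl ether (THF/DMPU, –78 → –30 °C), a trans-selective alkylation with ample precedent for such dianions, to give (3S,4S,5R)-5-[(E)-heptadec-13-en-1-yl]-4-hydroxy-3-{[(4-methoxybenzyl)oxy]methyl}-5-methyloxolan-2-one F7. Oxidative removal of the 4-methoxybenzyl group (DDQ, CH2Cl2/pH 7 buffer, 0 °C) leaves the isolated alkene untouched and gives 18.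

Step 5. The unprotected hydroxy enol lactone 12 can dehydrate to 5-methylidenefuran-2(5H)-one before it is silylated. The fallback sets out from 11 and comes back at 13, protecting before the ring is closed so that 12 never forms. Treatment of 11 with TBSCl (2.5 equiv) and imidazole in DMF gives tert-butyldimethylsilyl (S)-3-[(tert-butyldimethylsilyl)oxy]pent-4-ynoate F8, which is not isolated. Its silyl ester is cleaved with K2CO3 in MeOH/THF/H2O at 0 °C to (S)-3-[(tert-butyldimethylsilyl)oxy]pent-4-ynoic acid F9. AuCl (5 mol %) in MeCN at 20 °C then cyclises F9 to 13.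

**Further compounds**
F1 | step 6 | benzyl 3-[(2R,3S)-3-[(tert-butyldimethylsilyl)oxy]-2-methyl-5-oxooxolan-2-yl]propanoate | O=C(CC[C@@]1(C)OC(=O)C[C@@H]1O[Si](C)(C)C(C)(C)C)OCc1ccccc1
F2 | step 6 | 3-[(2R,3S)-3-[(tert-butyldimethylsilyl)oxy]-2-methyl-5-oxooxolan-2-yl]propanoic acid | OC(=O)CC[C@@]1(C)OC(=O)C[C@@H]1O[Si](C)(C)C(C)(C)C
F3 | step 6 | 1,3-dioxoisoindolin-2-yl 3-[(2R,3S)-3-[(tert-butyldimethylsilyl)oxy]-2-methyl-5-oxooxolan-2-yl]propanoate | O=C(CC[C@@]1(C)OC(=O)C[C@@H]1O[Si](C)(C)C(C)(C)C)ON1C(=O)c2ccccc2C1=O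
F4 | step 6 | (E)-15-chloropentadec-4-ene | CCC/C=C/CCCCCCCCCCCl
F5 | step 6 | (E)-pentadec-11-en-1-ylmagnesium chloride | CCC/C=C/CCCCCCCCCC[Mg]Cl
F6 | step 6 | bis[(E)-pentadec-11-en-1-yl]zinc | CCC/C=C/CCCCCCCCCC[Zn]CCCCCCCCCC/C=C/CCC
F7 | step 8 | (3S,4S,5R)-5-[(E)-heptadec-13-en-1-yl]-4-hydroxy-3-{[(4-methoxybenzyl)oxy]methyl}-5-methyloxolan-2-one | CCC/C=C/CCCCCCCCCCCC[C@@]1(C)OC(=O)[C@@H](COCc2ccc(OC)cc2)[C@@H]1O
F8 | step 5 | tert-butyldimethylsilyl (S)-3-[(tert-butyldimethylsilyl)oxy]pent-4-ynoate | CC(C)(C)[Si](C)(C)OC(=O)C[C@H](O[Si](C)(C)C(C)(C)C)C#C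
F9 | step 5 | (S)-3-[(tert-butyldimethylsilyl)oxy]pent-4-ynoic acid | OC(=O)C[C@H](O[Si](C)(C)C(C)(C)C)C#C
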